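**Retrosynthetic overview**

1. Menaquinone-8 is cut at C1'–C2' (the quinone-bound CH2 and the first vinylic CH) into 2-(chloromethyl)-3-methyl-1,4-naphthoquinone, a C38 terminal alkyne and Me3Al, joined in one pot by Zr-catalysed methylalumination and Ni-catalysed alkenylalane/CH2Cl coupling.
2. Enabling feature: C1' is a CH2 on C3 of the quinone ring (ring B), so a C1'–Cl bond is an allylic chloride vinylogous to the C1 carbonyl and adds readily to zerovalent nickel; C2'(H)=C3'(CH3) is an E-trisubstituted alkene with exactly the H/CH3 pattern that syn-methylmetalation of a terminal alkyne writes.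
3. The C38 alkyne comes from geranylgeranyl phenyl sulfone and a C18 ω-bromo silyl-enyne (sulfone alkylation, Pd/hydride desulfonylation, desilylation); the C18 piece comes from farnesyl bromide and lithiated 1-(trimethylsilyl)propyne, then E-selective SeO2 ω-hydroxylation and bromination.
4. The chloromethylquinone comes from menadione, formaldehyde and HCl.
5. No ring is formed in the route: ring A (benzo) and ring B (quinone) are bought intact in menadione. Of the seven E-alkenes, five come from all-E farnesyl and geranylgeranyl stock, one is fixed in step 2 and one in the key step.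

Key step: step 10

Assumption: commercial (2E,6E)-farnesyl bromide and (2E,6E,10E)-geranylgeraniol are taken as the isomerically pure all-E compounds. The sulfonyl-bearing carbon of 11 forms as a racemate, which is irrelevant because that centre is erased in step 7.

**Route**

Step 1
Reactants: 1 (2E,6E)-farnesyl bromide; 2 1-(trimethylsilyl)propyne
Product: 4 trimethyl[(5E,9E)-6,10,14-trimethylpentadeca-5,9,13-trien-1-yn-1-yl]silane, via lithiated silylpropyne 3 (not isolated)
Conditions: 2, n-BuLi, THF, −40 °C; then 1, −78 °C → −20 °C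
Reagents that add atoms: none
Why: Propargylation of a primary allylic bromide by SN2 at its α-carbon with the silyl-capped propargyl lithium 3 should leave the alkene geometry untouched, the bulky silyl group steering bond formation to the propargylic rather than the allenic carbon.

Step 2
Reactants: 4 trimethyl[(5E,9E)-6,10,14-trimethylpentadeca-5,9,13-trien-1-yn-1-yl]silane
Product: 5 (2E,6E,10E)-2,6,10-trimethyl-15-(trimethylsilyl)pentadeca-2,6,10-trien-14-yn-1-ol
Conditions: SeO2 (cat.), t-BuOOH, salicylic acid (cat.), CH2Cl2, 0 °C → rt, stopped at partial conversion, 4 recycled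
Reagents that add atoms: selenium dioxide O=[Se]=O (catalytic oxygen carrier); tert-butyl hydroperoxide CC(C)(C)OO (terminal oxygen source)
Why: Riley-type allylic oxidation (ene reaction, then [2,3]-sigmatropic shift of the allylseleninic acid) is fastest at the terminal gem-dimethyl alkene and should deliver the E-configured CH2OH, which fixes the geometry of this alkene for the rest of the route.

Step 3
Reactants: 5 (2E,6E,10E)-2,6,10-trimethyl-15-(trimethylsilyl)pentadeca-2,6,10-trien-14-yn-1-ol
Product: 6 [(5E,9E,13E)-15-bromo-6,10,14-trimethylpentadeca-5,9,13-trien-1-yn-1-yl]trimethylsilane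
Conditions: CBr4, PPh3, CH2Cl2, −10 °C → 0 °C
Reagents that add atoms: carbon tetrabromide BrC(Br)(Br)Br
Why: The Appel reaction converts a primary allylic alcohol to the bromide under neutral conditions, without allylic transposition and without touching the alkynylsilane.

Step 4
Reactants: 7 (2E,6E,10E)-geranylgeraniol
Product: 8 (2E,6E,10E)-geranylgeranyl bromide
Conditions: PBr3, Et2O, −10 °C → 0 °C, used crude
Reagents that add atoms: phosphorus tribromide BrP(Br)Br
Why: Low-temperature PBr3 bromination of a primary allylic polyprenol is the standard SN2 conversion and should retain the E geometry.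

Step 5
Reactants: 8 (2E,6E,10E)-geranylgeranyl bromide
Product: 9 (2E,6E,10E)-geranylgeranyl phenyl sulfone
Conditions: PhSO2Na, DMF, rt
Reagents that add atoms: sodium benzenesulfinate [Na+].[O-]S(=O)c1ccccc1
Why: S-alkylation of the ambident sulfinate by SN2 at the primary allylic carbon in a dipolar aprotic solvent should give the primary allylic sulfone.

Step 6
Reactants: 9 (2E,6E,10E)-geranylgeranyl phenyl sulfone; 6 [(5E,9E,13E)-15-bromo-6,10,14-trimethylpentadeca-5,9,13-trien-1-yn-1-yl]trimethylsilane
Product: 11 trimethyl[(5E,9E,13E,17E,21E,25E)-6,10,14,18,22,26,30-heptamethyl-16-(phenylsulfonyl)hentriaconta-5,9,13,17,21,25,29-heptaen-1-yn-1-yl]silane (racemic at C16), via lithiated sulfone 10 (not isolated)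
Conditions: n-BuLi, THF, −78 °C; then 6, −78 °C → −40 °C
Reagents that add atoms: none
Why: Allylic sulfone alkylation (Julia-type sulfone-anion coupling) should join the sulfonyl-stabilised carbanion at its α-carbon to the primary allylic bromide by SN2 without change of alkene geometry; the new sulfonyl-bearing centre is racemic and is removed in step 7, and the capped alkyne offers no acidic hydrogen.

Step 7
Reactants: 11 trimethyl[(5E,9E,13E,17E,21E,25E)-6,10,14,18,22,26,30-heptamethyl-16-(phenylsulfonyl)hentriaconta-5,9,13,17,21,25,29-heptaen-1-yn-1-yl]silane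
Product: 12 trimethyl[(5E,9E,13E,17E,21E,25E)-6,10,14,18,22,26,30-heptamethylhentriaconta-5,9,13,17,21,25,29-heptaen-1-yn-1-yl]silane
Conditions: PdCl2(dppp) (cat.), LiEt3BH, THF, 0 °C
Reagents that add atoms: none
Why: In this Tsuji–Trost-type hydrogenolysis, zerovalent palladium (formed in the flask from the divalent palladium precatalyst and hydride) ionises the allylic C–SO2Ph bond to a syn π-allyl complex and hydride should be delivered to the less substituted terminus, so the alkene stays in place and E; the silyl-capped alkyne is inert to the borohydride.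

Step 8
Reactants: 12 trimethyl[(5E,9E,13E,17E,21E,25E)-6,10,14,18,22,26,30-heptamethylhentriaconta-5,9,13,17,21,25,29-heptaen-1-yn-1-yl]silane
Product: 13 (5E,9E,13E,17E,21E,25E)-6,10,14,18,22,26,30-heptamethylhentriaconta-5,9,13,17,21,25,29-heptaen-1-yne
Conditions: K2CO3 (cat.), MeOH/THF, rt
Reagents that add atoms: none
Why: Base-catalysed methanolysis of the C(sp)–Si bond (protodesilylation) should free the terminal alkyne and leave the seven alkenes untouched.

Step 9
Reactants: 14 menadione (2-methyl-1,4-naphthoquinone)
Product: 15 2-(chloromethyl)-3-methyl-1,4-naphthoquinone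
Conditions: 37% aq. HCHO, HCl (gas), AcOH, rt; product kept cold and used promptly
Reagents that add atoms: formaldehyde C=O; hydrogen chloride Cl
Why: Blanc-type chloromethylation can only occur at C3, the single unsubstituted position of ring B, and should give the electrophile directly at the quinone oxidation level.

Step 10
Reactants: 13 (5E,9E,13E,17E,21E,25E)-6,10,14,18,22,26,30-heptamethylhentriaconta-5,9,13,17,21,25,29-heptaen-1-yne; 15 2-(chloromethyl)-3-methyl-1,4-naphthoquinone
Product: 17 menaquinone-8, via alkenylalane 16 (not isolated)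
Conditions: Me3Al, Cp2ZrCl2 (cat.), ClCH2CH2Cl, rt; excess Me3Al and solvent evaporated, residue in THF; then 15, NiCl2(PPh3)2/n-BuLi (cat., pre-reduced to zerovalent nickel), THF, −20 °C → rt; dilute HCl work-up
Reagents that add atoms: trimethylaluminium C[Al](C)C
Why: The methylzirconocene species formed from Cp2ZrCl2 and Me3Al adds CH3 and metal syn across the terminal C≡C of 13 with the metal on the terminal carbon, and transmetalation gives the (E)-alkenyldimethylalane 16 carrying the C3' methyl. Zerovalent nickel then inserts into the C1'–Cl bond of 15, the alkenyl group moves from aluminium to nickel, and reductive elimination forms C1'–C2' with retention of alkene geometry. The closest known reaction type is Negishi methylalumination followed by nickel-catalysed coupling of an alkenylalane with a benzylic or allylic chloride, a coupling known for chloromethylated para-quinones. No ring is closed and no stereocentre is formed; the only stereo-element, the E C2'=C3' alkene, is set by the syn carbometalation and kept by the stereoretentive coupling. The step needs terminal-aluminium regioselectivity, reaction of the alkyne only, and coupling at CH2Cl instead of addition to the quinone carbonyls; these are secured by the unbranched terminal alkyne, by the inertness of the seven trisubstituted alkenes to carbometalation, and by stripping excess Me3Al and running the fast oxidative addition cold. One operation thus installs a methyl group, an E-trisubstituted alkene and the fragment-joining bond, and delivers the unprotected quinone at its final oxidation level.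

**Compound list**

1 | (2E,6E)-farnesyl bromide | CC(C)=CCC/C(C)=C/CC/C(C)=C/CBr | starting material
2 | 1-(trimethylsilyl)propyne | CC#C[Si](C)(C)C | starting material
3 | 3-lithio-1-(trimethylsilyl)propyne | [Li]CC#C[Si](C)(C)C | intermediate
4 | trimethyl[(5E,9E)-6,10,14-trimethylpentadeca-5,9,13-trien-1-yn-1-yl]silane | CC(C)=CCC/C(C)=C/CC/C(C)=C/CCC#C[Si](C)(C)C | intermediate
5 | (2E,6E,10E)-2,6,10-trimethyl-15-(trimethylsilyl)pentadeca-2,6,10-trien-14-yn-1-ol | OC/C(C)=C/CC/C(C)=C/CC/C(C)=C/CCC#C[Si](C)(C)C | intermediate
6 | [(5E,9E,13E)-15-bromo-6,10,14-trimethylpentadeca-5,9,13-trien-1-yn-1-yl]trimethylsilane | BrC/C(C)=C/CC/C(C)=C/CC/C(C)=C/CCC#C[Si](C)(C)C | intermediate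
7 | (2E,6E,10E)-geranylgeraniol | CC(C)=CCC/C(C)=C/CC/C(C)=C/CC/C(C)=C/CO | starting material
8 | (2E,6E,10E)-geranylgeranyl bromide | CC(C)=CCC/C(C)=C/CC/C(C)=C/CC/C(C)=C/CBr | intermediate
9 | (2E,6E,10E)-geranylgeranyl phenyl sulfone | CC(C)=CCC/C(C)=C/CC/C(C)=C/CC/C(C)=C/CS(=O)(=O)c1ccccc1 | intermediate
10 | 1-lithio-(2E,6E,10E)-geranylgeranyl phenyl sulfone | CC(C)=CCC/C(C)=C/CC/C(C)=C/CC/C(C)=C/C([Li])S(=O)(=O)c1ccccc1 | intermediate
11 | trimethyl[(5E,9E,13E,17E,21E,25E)-6,10,14,18,22,26,30-heptamethyl-16-(phenylsulfonyl)hentriaconta-5,9,13,17,21,25,29-heptaen-1-yn-1-yl]silane, racemic at C16 | CC(C)=CCC/C(C)=C/CC/C(C)=C/CC/C(C)=C/C(S(=O)(=O)c1ccccc1)C/C(C)=C/CC/C(C)=C/CC/C(C)=C/CCC#C[Si](C)(C)C | intermediate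
12 | trimethyl[(5E,9E,13E,17E,21E,25E)-6,10,14,18,22,26,30-heptamethylhentriaconta-5,9,13,17,21,25,29-heptaen-1-yn-1-yl]silane | CC(C)=CCC/C(C)=C/CC/C(C)=C/CC/C(C)=C/CC/C(C)=C/CC/C(C)=C/CC/C(C)=C/CCC#C[Si](C)(C)C | intermediate
13 | (5E,9E,13E,17E,21E,25E)-6,10,14,18,22,26,30-heptamethylhentriaconta-5,9,13,17,21,25,29-heptaen-1-yne | CC(C)=CCC/C(C)=C/CC/C(C)=C/CC/C(C)=C/CC/C(C)=C/CC/C(C)=C/CC/C(C)=C/CCC#C | intermediate
14 | menadione (2-methyl-1,4-naphthoquinone) | CC1=CC(=O)c2ccccc2C1=O | starting material
15 | 2-(chloromethyl)-3-methyl-1,4-naphthoquinone | CC1=C(CCl)C(=O)c2ccccc2C1=O | intermediate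
16 | dimethyl[(1E,5E,9E,13E,17E,21E,25E)-2,6,10,14,18,22,26,30-octamethylhentriaconta-1,5,9,13,17,21,25,29-octaen-1-yl]alumane | CC(C)=CCC/C(C)=C/CC/C(C)=C/CC/C(C)=C/CC/C(C)=C/CC/C(C)=C/CC/C(C)=C/CC/C(C)=C/[Al](C)C | intermediate
17 | menaquinone-8, 2-methyl-3-[(2E,6E,10E,14E,18E,22E,26E)-3,7,11,15,19,23,27,31-octamethyldotriaconta-2,6,10,14,18,22,26,30-octaen-1-yl]naphthalene-1,4-dione | CC(C)=CCC/C(C)=C/CC/C(C)=C/CC/C(C)=C/CC/C(C)=C/CC/C(C)=C/CC/C(C)=C/CC/C(C)=C/CC1=C(C)C(=O)c2ccccc2C1=O | target

**Count and risks**

Total step count: 10. Longest linear sequence: 7 steps (steps 1, 2, 3, 6, 7, 8, 10 from farnesyl bromide).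

Steps most likely to fail:

Step 2. The ene oxidation may also attack the two internal trisubstituted alkenes or the propargylic CH2, and the allylic alcohol may be over-oxidised to the enal, so site selectivity may be poor at useful conversion. The fallback sets out from 4 and comes back at 5; it singles out the terminal alkene by bromohydrin formation instead of an ene reaction and rebuilds the E-allylic alcohol by olefination. NBS in aqueous THF at 0 °C should give the terminal bromohydrin (6E,10E)-3-bromo-2,6,10-trimethyl-15-(trimethylsilyl)pentadeca-6,10-dien-14-yn-2-ol F1. NaH in THF should close it to the terminal epoxide trimethyl[(5E,9E)-12-(3,3-dimethyloxiran-2-yl)-6,10-dimethyldodeca-5,9-dien-1-yn-1-yl]silane F2. H5IO6 in THF/Et2O should cleave the epoxide to the aldehyde (4E,8E)-4,8-dimethyl-13-(trimethylsilyl)trideca-4,8-dien-12-ynal F3. Wittig olefination with the stabilised ylide Ph3P=C(CH3)CO2Et should give, E-selectively, the enoate ethyl (2E,6E,10E)-2,6,10-trimethyl-15-(trimethylsilyl)pentadeca-2,6,10-trien-14-ynoate F4, and i-Bu2AlH in CH2Cl2 at −78 °C should reduce it to 5.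

Step 7. The palladium hydride may add to the silyl alkyne (semi-reduction), or hydride may be delivered to the tertiary allyl terminus and move the alkene out of place. The fallback sets out from 7 and 6 and comes back at 12; it avoids the sulfone altogether and replaces steps 6 and 7 by an allylbarium coupling. Corey–Kim-type chlorination of 7 (NCS, Me2S, CH2Cl2, −40 °C → 0 °C) should give (2E,6E,10E)-geranylgeranyl chloride F5. Active barium (from BaI2 and two equivalents of lithium biphenylide, THF, −78 °C) should insert to give (2E,6E,10E)-geranylgeranylbarium chloride F6. Addition of 6 at −78 °C should then give 12 directly, since allylbarium reagents couple with allylic halides at the α-carbon of both partners with retention of alkene geometry.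

Step 10. Residual methyl- or alkenylaluminium may add to the quinone carbonyls, zerovalent nickel may reduce the quinone by electron transfer, or the carboalumination may be incomplete or not fully regioselective. The fallback sets out from 14 and from alane 16 and comes back at 17; it forms the same bond at the hydroquinone dimethyl ether oxidation level. Reduction of 14 with Na2S2O4 and methylation (Me2SO4, KOH) should give 1,4-dimethoxy-2-methylnaphthalene F7. Chloromethylation (paraformaldehyde, conc. HCl) should give 2-(chloromethyl)-1,4-dimethoxy-3-methylnaphthalene F8. Pd(PPh3)4-catalysed coupling of F8 with 16 in THF (alkenylalane with benzylic chloride, stereoretentive) should give 2-[(2E,6E,10E,14E,18E,22E,26E)-3,7,11,15,19,23,27,31-octamethyldotriaconta-2,6,10,14,18,22,26,30-octaen-1-yl]-1,4-dimethoxy-3-methylnaphthalene F9. Oxidative demethylation with (NH4)2Ce(NO3)6 in MeCN/H2O/CH2Cl2 at 0 °C should then give 17.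

Further compounds
F1 | step 2 | (6E,10E)-3-bromo-2,6,10-trimethyl-15-(trimethylsilyl)pentadeca-6,10-dien-14-yn-2-ol (racemic) | CC(C)(O)C(Br)CC/C(C)=C/CC/C(C)=C/CCC#C[Si](C)(C)C
F2 | step 2 | trimethyl[(5E,9E)-12-(3,3-dimethyloxiran-2-yl)-6,10-dimethyldodeca-5,9-dien-1-yn-1-yl]silane (racemic) | CC1(C)OC1CC/C(C)=C/CC/C(C)=C/CCC#C[Si](C)(C)C
F3 | step 2 | (4E,8E)-4,8-dimethyl-13-(trimethylsilyl)trideca-4,8-dien-12-ynal | O=CCC/C(C)=C/CC/C(C)=C/CCC#C[Si](C)(C)C
F4 | step 2 | ethyl (2E,6E,10E)-2,6,10-trimethyl-15-(trimethylsilyl)pentadeca-2,6,10-trien-14-ynoate | CCOC(=O)/C(C)=C/CC/C(C)=C/CC/C(C)=C/CCC#C[Si](C)(C)C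
F5 | step 7 | (2E,6E,10E)-geranylgeranyl chloride | CC(C)=CCC/C(C)=C/CC/C(C)=C/CC/C(C)=C/CCl
F6 | step 7 | (2E,6E,10E)-geranylgeranylbarium chloride | CC(C)=CCC/C(C)=C/CC/C(C)=C/CC/C(C)=C/C[Ba]Cl
F7 | step 10 | 1,4-dimethoxy-2-methylnaphthalene | COc1cc(C)c(OC)c2ccccc12
F8 | step 10 | 2-(chloromethyl)-1,4-dimethoxy-3-methylnaphthalene | COc1c(C)c(CCl)c(OC)c2ccccc12
F9 | step 10 | 2-[(2E,6E,10E,14E,18E,22E,26E)-3,7,11,15,19,23,27,31-octamethyldotriaconta-2,6,10,14,18,22,26,30-octaen-1-yl]-1,4-dimethoxy-3-methylnaphthalene | CC(C)=CCC/C(C)=C/CC/C(C)=C/CC/C(C)=C/CC/C(C)=C/CC/C(C)=C/CC/C(C)=C/CC/C(C)=C/Cc1c(C)c(OC)c2ccccc2c1OC
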